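The C3–C4 bond of ring A (labdane numbering) is the strategic disconnection. The gem-dimethyl carbon C4 next to ring-fusion carbon C5 is the isopropenyl carbon of (S)-carvone, which supplies ring B and C5. Two enolate alkylations set C10 (methyl, then a 3-iodopropyl arm anti to isopropenyl), so the trans fusion is fixed before ring A exists. The key step exploits this C4/C5 feature: hydrogen-atom transfer from a manganese hydride makes the tertiary C4 radical, and nickel couples it with the primary C3 iodide. One operation closes ring A and creates the quaternary gem-dimethyl centre, leaving no functional group behind. A Negishi coupling adds the glyceride side chain; allylic oxidation installs the C7 ketone.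

Key step: step 6

Numbering used throughout (labdane): ring A = C1, C2, C3, C4, C5, C10; ring B = C5, C6, C7, C8, C9, C10. C4 carries the two methyls, C10 the angular methyl, C8 the vinylic methyl, C7 the ketone, and C9 the side chain C11–C15 (C13 bears the methyl, C15 is the ester carbon).

Assumption: the target is read from its SMILES as the ent-labdane glyceride (5R,10R,13R, glycerol 2R), and compounds 1, 6 and 8 are taken as commercial single enantiomers.

Step 1
Reactants: 1 methyl hydrogen (R)-3-methylglutarate
Product: 3 (4R)-4-methyloxan-2-one, via hydroxy ester 2 (not isolated)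
Conditions: BH3·SMe2, THF, 0 °C → rt; MeOH quench; then TsOH·H2O (cat.), CH2Cl2, rt
Reagents that add atoms: none
Why: Borane reduces the free carboxylic acid much faster than the methyl ester (chemoselective borane reduction) and the δ-hydroxy ester then lactonizes under acid catalysis to the six-membered lactone, the stereocentre being untouched so that the two chain ends stay differentiated.

Step 2
Reactants: 3 (4R)-4-methyloxan-2-one
Product: 5 (3S)-5-iodo-3-methylpentanoic acid, via silyl ester 4 (not isolated)
Conditions: Me3SiI, CH2Cl2, rt → 40 °C, dark; then H2O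
Reagents that add atoms: iodotrimethylsilane, C[Si](C)(C)I
Why: O-Silylation of the lactone carbonyl activates the ring O–CH2 carbon for SN2 attack by iodide (lactone cleavage with iodotrimethylsilane), which places iodine on the carbon that becomes C11 and leaves a silyl ester that water hydrolyses to the acid.

Step 3
Reactants: 5 (3S)-5-iodo-3-methylpentanoic acid; 6 (S)-solketal, [(4S)-2,2-dimethyl-1,3-dioxolan-4-yl]methanol
Product: 7 [(4R)-2,2-dimethyl-1,3-dioxolan-4-yl]methyl (3S)-5-iodo-3-methylpentanoate
Conditions: DCC, DMAP (cat.), CH2Cl2, 0 °C → rt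
Reagents that add atoms: none
Why: Steglich esterification (carbodiimide activation, acyl transfer by DMAP) should join the acid to the primary hydroxyl of the acetonide faster than the carboxylate can displace the primary iodide, and neither stereocentre takes part.

Step 4
Reactants: 8 (S)-(+)-carvone
Product: 10 (5S)-2,6-dimethyl-5-(prop-1-en-2-yl)cyclohex-2-en-1-one (6-methylcarvone; C6 epimer mixture), via lithium dienolate 9 (not isolated)
Conditions: LiN(i-Pr)2, THF, −78 °C; then MeI, −78 → 0 °C
Reagents that add atoms: iodomethane, CI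
Why: The hindered amide base removes an α′ proton under kinetic control to give the cross-conjugated dienolate, which is methylated by SN2 (kinetic enolate alkylation); the C6 configuration formed here is erased in step 5 and need not be controlled.

Step 5
Reactants: 10 6-methylcarvone (C6 epimer mixture)
Product: 12 (5R,6R)-6-(3-iodopropyl)-2,6-dimethyl-5-(prop-1-en-2-yl)cyclohex-2-en-1-one, via lithium enolate 11 (not isolated)
Conditions: LiN(i-Pr)2 (1.0 equiv), THF, −78 → −30 °C; DMPU; then added to I(CH2)3I (4 equiv), THF, −78 → 0 °C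
Reagents that add atoms: 1,3-diiodopropane, ICCCI
Why: Deprotonation of the α′ methine gives a tetrasubstituted enolate in which the C5 isopropenyl group lies pseudo-axial to avoid allylic strain with the C6 methyl, so the diiodide should be attacked from the opposite face (diastereoselective enolate alkylation) and the new quaternary C10 should carry the iodopropyl arm trans to isopropenyl; the excess of diiodide and inverse addition hold back double alkylation.

Step 6
Reactants: 12 (5R,6R)-6-(3-iodopropyl)-2,6-dimethyl-5-(prop-1-en-2-yl)cyclohex-2-en-1-one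
Product: 13 (4aR,8aR)-2,5,5,8a-tetramethyl-4a,5,6,7,8,8a-hexahydronaphthalen-1(4H)-one
Conditions: Mn(dpm)3 (20 mol %), Ni(acac)2 (10 mol %), PhSiH3 (2 equiv, slow addition), K2CO3, ClCH2CH2Cl/(CF3)2CHOH, 25 °C, 0.01 M
Reagents that add atoms: none
Why: Proposed new method: this is an intramolecular version of the closest known reaction type, the intermolecular Mn/Ni dual-catalytic Markovnikov hydroalkylation of unactivated 1,1-disubstituted olefins with primary alkyl iodides, in which the manganese hydride formed from Mn(dpm)3 and PhSiH3 transfers a hydrogen atom to the CH2 terminus of the electron-rich isopropenyl group to give the tertiary C4 radical while low-valent nickel inserts into the primary C3–I bond. Capture of the radical at nickel should give a seven-membered dialkylnickel ring whose C(sp3)–C(sp3) reductive elimination forms the C3–C4 bond. Ring A thus closes as a six-membered carbocycle by reductive elimination and not by radical attack on a π bond, so the 7-endo attack of a free C3 radical on the isopropenyl CH2 is the competing closure to be suppressed. No stereocentre is created, because C4 becomes a gem-dimethyl quaternary carbon; the trans ring fusion follows from the C5 and C10 configurations of 12, which hold the two reacting arms trans-diequatorial and gauche on ring B. The step needs coupling to win over plain alkene reduction, alkene isomerization and hydrodeiodination, which slow silane addition at high dilution and the enforced proximity of the two termini should favour. Any conjugate reduction of the C7=C8 enone bond would be harmless, since step 7 reduces that bond anyway.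

Step 7
Reactants: 13 (4aR,8aR)-2,5,5,8a-tetramethyl-4a,5,6,7,8,8a-hexahydronaphthalen-1(4H)-one
Product: 15 (4aR,8aR)-2,5,5,8a-tetramethyl-3,4,4a,5,6,7,8,8a-octahydronaphthalen-1-yl trifluoromethanesulfonate, via lithium enolate 14 (not isolated)
Conditions: LiBH(s-Bu)3, THF, −78 °C; then PhNTf2, −78 °C → rt
Reagents that add atoms: N-phenylbis(trifluoromethanesulfonimide), O=S(=O)(N(c1ccccc1)S(=O)(=O)C(F)(F)F)C(F)(F)F
Why: The bulky borohydride should add hydride 1,4 at the unhindered C7 of the enone, whose carbonyl is shielded by the quaternary C10 (conjugate reduction), and the regiodefined tetrasubstituted enolate is trapped on oxygen by PhNTf2 (enol triflate formation), C5 and C10 staying as set.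

Step 8
Reactants: 7 [(4R)-2,2-dimethyl-1,3-dioxolan-4-yl]methyl (3S)-5-iodo-3-methylpentanoate; 15 enol triflate of step 7
Product: 17 [(4R)-2,2-dimethyl-1,3-dioxolan-4-yl]methyl (3R)-3-methyl-5-[(4aR,8aR)-2,5,5,8a-tetramethyl-3,4,4a,5,6,7,8,8a-octahydronaphthalen-1-yl]pentanoate, via alkylzinc iodide 16 (not isolated)
Conditions: Zn dust (activated with BrCH2CH2Br and Me3SiCl), LiCl, THF, 35 °C; then 15, Pd(OAc)2 (5 mol %), SPhos (10 mol %), THF/NMP, 60 °C
Reagents that add atoms: none
Why: Zinc inserts into the primary C–I bond without touching ester or acetal, and Negishi sp2–sp3 coupling at zerovalent palladium bearing the bulky electron-rich biarylphosphine should form the C9–C11 bond, the ligand being chosen to speed oxidative addition at the hindered triflate and reductive elimination ahead of β-hydride elimination.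

Step 9
Reactants: 17 coupled alkene of step 8
Product: 18 [(4R)-2,2-dimethyl-1,3-dioxolan-4-yl]methyl (3R)-3-methyl-5-[(4aR,8aR)-2,5,5,8a-tetramethyl-3-oxo-3,4,4a,5,6,7,8,8a-octahydronaphthalen-1-yl]pentanoate
Conditions: CrO3, 3,5-dimethylpyrazole, CH2Cl2, −20 °C
Reagents that add atoms: chromium trioxide, O=[Cr](=O)=O
Why: Allylic oxidation by the hexavalent chromium–pyrazole complex should attack the ring methylene C7 next to the tetrasubstituted C8=C9 bond, as in related 8-ene decalins of the drimane and labdane series, because the side-chain methylene C11 is screened by the C10 methyl and C1, while the non-acidic medium spares acetonide and ester.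

Step 10
Reactants: 18 enone acetonide of step 9
Product: 19 (2R)-2,3-dihydroxypropyl (3R)-3-methyl-5-[(4aR,8aR)-2,5,5,8a-tetramethyl-3-oxo-3,4,4a,5,6,7,8,8a-octahydronaphthalen-1-yl]pentanoate (target)
Conditions: AcOH/H2O (4:1), 25 → 40 °C
Reagents that add atoms: none
Why: Mild aqueous acid hydrolyses the isopropylidene acetal (acetal hydrolysis) while the ester survives, the short mild treatment limiting acyl migration to the secondary hydroxyl, and the glycerol stereocentre is retained because no bond to it is broken.

Compound list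
1 | methyl hydrogen (R)-3-methylglutarate, (3R)-5-methoxy-3-methyl-5-oxopentanoic acid | COC(=O)C[C@H](C)CC(=O)O | starting material
2 | methyl (3R)-5-hydroxy-3-methylpentanoate | COC(=O)C[C@H](C)CCO | intermediate
3 | (4R)-4-methyloxan-2-one | O=C1C[C@H](C)CCO1 | intermediate
4 | trimethylsilyl (3S)-5-iodo-3-methylpentanoate | C[Si](C)(C)OC(=O)C[C@H](C)CCI | intermediate
5 | (3S)-5-iodo-3-methylpentanoic acid | OC(=O)C[C@H](C)CCI | intermediate
6 | (S)-solketal, [(4S)-2,2-dimethyl-1,3-dioxolan-4-yl]methanol | OC[C@H]1COC(C)(C)O1 | starting material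
7 | [(4R)-2,2-dimethyl-1,3-dioxolan-4-yl]methyl (3S)-5-iodo-3-methylpentanoate | ICC[C@@H](C)CC(=O)OC[C@H]1COC(C)(C)O1 | intermediate
8 | (S)-(+)-carvone, (5S)-2-methyl-5-(prop-1-en-2-yl)cyclohex-2-en-1-one | CC1=CC[C@@H](CC1=O)C(C)=C | starting material
9 | lithium dienolate of 8 (O-lithio, C1=C6 enolate) | CC1=CC[C@@H](C=C1O[Li])C(C)=C | intermediate
10 | (5S)-2,6-dimethyl-5-(prop-1-en-2-yl)cyclohex-2-en-1-one, C6 epimer mixture | CC1=CC[C@@H](C(C)C1=O)C(C)=C | intermediate
11 | lithium enolate of 10 (tetrasubstituted C1=C6 enolate) | CC1=CC[C@@H](C(C)=C1O[Li])C(C)=C | intermediate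
12 | (5R,6R)-6-(3-iodopropyl)-2,6-dimethyl-5-(prop-1-en-2-yl)cyclohex-2-en-1-one | CC1=CC[C@H](C(C)=C)[C@@](C)(CCCI)C1=O | intermediate
13 | (4aR,8aR)-2,5,5,8a-tetramethyl-4a,5,6,7,8,8a-hexahydronaphthalen-1(4H)-one (trans-fused) | CC1=CC[C@@H]2C(C)(C)CCC[C@@]2(C)C1=O | intermediate
14 | lithium (4aR,8aR)-2,5,5,8a-tetramethyl-3,4,4a,5,6,7,8,8a-octahydronaphthalen-1-olate | CC1=C(O[Li])[C@]2(C)CCCC(C)(C)[C@H]2CC1 | intermediate
15 | (4aR,8aR)-2,5,5,8a-tetramethyl-3,4,4a,5,6,7,8,8a-octahydronaphthalen-1-yl trifluoromethanesulfonate | CC1=C(OS(=O)(=O)C(F)(F)F)[C@]2(C)CCCC(C)(C)[C@H]2CC1 | intermediate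
16 | alkylzinc iodide from 7, {(3S)-5-{[(4R)-2,2-dimethyl-1,3-dioxolan-4-yl]methoxy}-3-methyl-5-oxopentyl}zinc iodide | I[Zn]CC[C@@H](C)CC(=O)OC[C@H]1COC(C)(C)O1 | intermediate
17 | [(4R)-2,2-dimethyl-1,3-dioxolan-4-yl]methyl (3R)-3-methyl-5-[(4aR,8aR)-2,5,5,8a-tetramethyl-3,4,4a,5,6,7,8,8a-octahydronaphthalen-1-yl]pentanoate | CC1=C(CC[C@@H](C)CC(=O)OC[C@H]2COC(C)(C)O2)[C@]3(C)CCCC(C)(C)[C@H]3CC1 | intermediate
18 | [(4R)-2,2-dimethyl-1,3-dioxolan-4-yl]methyl (3R)-3-methyl-5-[(4aR,8aR)-2,5,5,8a-tetramethyl-3-oxo-3,4,4a,5,6,7,8,8a-octahydronaphthalen-1-yl]pentanoate | CC1=C(CC[C@@H](C)CC(=O)OC[C@H]2COC(C)(C)O2)[C@]3(C)CCCC(C)(C)[C@H]3CC1=O | intermediate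
19 | (2R)-2,3-dihydroxypropyl (3R)-3-methyl-5-[(4aR,8aR)-2,5,5,8a-tetramethyl-3-oxo-3,4,4a,5,6,7,8,8a-octahydronaphthalen-1-yl]pentanoate | CC1=C(CC[C@@H](C)CC(=O)OC[C@H](O)CO)[C@]2(C)CCCC(C)(C)[C@H]2CC1=O | target

Total step count: 10 steps.
Longest linear sequence: 7 steps (steps 4, 5, 6, 7, 8, 9, 10 from 8).

Steps most likely to fail

Step 6. Capture of the tertiary C4 radical at nickel may lose to plain reduction of the isopropenyl group, to hydrodeiodination, or to 7-endo closure by a free C3 radical. The fallback uses known chemistry, sets out from 10 and comes back at 13. Enolate 11 is alkylated with 2-(2-iodoethyl)-1,3-dioxolane under the conditions of step 5, again anti to isopropenyl, to give the dioxolane acetal F1. PPTS in wet acetone frees the aldehyde F2, and TsNHNH2 in MeOH condenses with the aldehyde in preference to the hindered enone carbonyl to give the N-tosylhydrazone F3. Fe(acac)3 and PhSiH3 in EtOH at 60 °C then generate the same tertiary C4 radical, which adds 6-exo to the hydrazone carbon (a known hydrogen-atom-transfer alkene–hydrazone cyclization) to give the cyclic tosylhydrazide F4. Heating F4 with NaOAc in EtOH expels sulfinate and then dinitrogen through the monoalkyl diazene, leaving C3 as a methylene, which is 13.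

Step 8. Oxidative addition at the tetrasubstituted triflate flanked by the quaternary C10 may be slow, so that β-hydride elimination or protonation of the alkylzinc reagent takes over. The fallback makes the C9–C11 bond by carbonyl addition instead; it sets out from 5 and 13 and comes back at 18, and it needs neither step 7 nor step 9. BH3·SMe2 reduces 5 to the iodo alcohol F5, and TBSCl with imidazole gives the silyl ether F6. Lithium–iodine exchange with t-BuLi in Et2O at −78 °C gives the alkyllithium F7, which, after transmetalation with CeCl3 if enolization interferes, adds 1,2 to the C9 carbonyl of 13 to give the tertiary allylic alcohol F8. Pyridinium chlorochromate in CH2Cl2 effects the Babler–Dauben oxidative 1,3-transposition to the enone silyl ether F9. CrO3 in H2SO4/acetone cleaves the silyl ether and oxidizes the primary alcohol to the acid F10, and DCC/DMAP esterification with 6 gives 18.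

Step 9. Site selectivity between the ring methylene C7 and the side-chain methylene C11 may be poor, and over-oxidation or loss of the acetonide may occur. The fallback moves the oxidation ahead of the coupling; it sets out from 15 and comes back at 18. In 15 the only allylic methylene is C7 and no acetonide is present, so oxidation with Rh2(cap)4 (dirhodium tetracaprolactamate, cat.) and t-BuOOH should give the keto triflate F11. This β-triflyloxy enone is activated for oxidative addition and is coupled with 16 under the conditions of step 8 to give 18 directly.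

Further compounds
F1 | step 6 | (5R,6R)-6-[2-(1,3-dioxolan-2-yl)ethyl]-2,6-dimethyl-5-(prop-1-en-2-yl)cyclohex-2-en-1-one | CC1=CC[C@H](C(C)=C)[C@@](C)(CCC2OCCO2)C1=O
F2 | step 6 | 3-[(1R,6R)-1,3-dimethyl-2-oxo-6-(prop-1-en-2-yl)cyclohex-3-en-1-yl]propanal | CC1=CC[C@H](C(C)=C)[C@@](C)(CCC=O)C1=O
F3 | step 6 | (E)-N-tosylhydrazone of F2 | CC1=CC[C@H](C(C)=C)[C@@](C)(CC/C=N/NS(=O)(=O)c2ccc(C)cc2)C1=O
F4 | step 6 | 13 carrying a 2-tosylhydrazinyl group at C3 (both C3 epimers) | CC1=CC[C@@H]2C(C)(C)C(NNS(=O)(=O)c3ccc(C)cc3)CC[C@@]2(C)C1=O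
F5 | step 8 | (3S)-5-iodo-3-methylpentan-1-ol | OCC[C@H](C)CCI
F6 | step 8 | tert-butyl{[(3S)-5-iodo-3-methylpentyl]oxy}dimethylsilane | CC(C)(C)[Si](C)(C)OCC[C@H](C)CCI
F7 | step 8 | [(3R)-5-(tert-butyldimethylsilyloxy)-3-methylpentyl]lithium | [Li]CC[C@@H](C)CCO[Si](C)(C)C(C)(C)C
F8 | step 8 | tertiary allylic alcohol from 1,2-addition of F7 to the C9 carbonyl of 13 (C9 epimer mixture) | CC1=CC[C@@H]2C(C)(C)CCC[C@@]2(C)C1(O)CC[C@@H](C)CCO[Si](C)(C)C(C)(C)C
F9 | step 8 | (4aR,8aR)-4-[(3R)-5-(tert-butyldimethylsilyloxy)-3-methylpentyl]-3,4a,8,8-tetramethyl-4a,5,6,7,8,8a-hexahydronaphthalen-2(1H)-one | CC1=C(CC[C@@H](C)CCO[Si](C)(C)C(C)(C)C)[C@]2(C)CCCC(C)(C)[C@H]2CC1=O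
F10 | step 8 | (3R)-3-methyl-5-[(4aR,8aR)-2,5,5,8a-tetramethyl-3-oxo-3,4,4a,5,6,7,8,8a-octahydronaphthalen-1-yl]pentanoic acid | CC1=C(CC[C@@H](C)CC(=O)O)[C@]2(C)CCCC(C)(C)[C@H]2CC1=O
F11 | step 9 | (4aR,8aR)-2,5,5,8a-tetramethyl-3-oxo-3,4,4a,5,6,7,8,8a-octahydronaphthalen-1-yl trifluoromethanesulfonate | CC1=C(OS(=O)(=O)C(F)(F)F)[C@]2(C)CCCC(C)(C)[C@H]2CC1=O
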